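## The problem

The target is a depside. The carboxyl group of ring A (2,4-dimethoxy-6-propylbenzoic acid) is esterified with O3 of ring B (a 2,3,4-trioxygenated 6-propylbenzoic acid), so the skeleton is two propyl-substituted benzoates joined by one aryl ester. Both partners of that ester are crowded: the acyl carbon lies between a methoxy and a propyl group, and the oxygen sits on C3 of ring B between the C2 and C4 hydroxyls. Ring B is the real difficulty, because three contiguous oxygens must be placed on a resorcylic acid and only the central one acylated while the flanking phenols stay free. The target has no stereocentre. A route through a saturated ring B creates two transient ones (C1 and C6) that vanish on aromatization, so only convergence of isomers matters, not stereocontrol. The depside ester is cleaved or transposed by hydroxide, alkoxide and amines, and acyl migration to the neighbouring phenols is possible. The 2,4-dihydroxy-6-alkylbenzoic acid decarboxylates in hot or strongly acidic media, and both rings are electron-rich, so the closing steps must be neutral and mild. The enabling feature is that C3 of ring B, flanked by the oxygen-bearing C2 and C4, is C2 of a cyclohexane-1,3-dione. At that oxidation level C3 accepts a diazo group, the flanking oxygens are carbonyls that need no protection, and C1 (carboxylate) and C6 (propyl) are what a Michael–Claisen annulation delivers.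

## Retrosynthesis

**13 to 12.** The last bond cut is the O–CH2 bond of a benzyl ester on the ring B carboxyl, so that target 13 comes from benzyl ester 12 by hydrogenolysis. A benzyl ester is preferred to a tert-butyl ester because acid cleavage would expose the resorcylic acid to protodecarboxylation and both activated rings to tert-butyl cations. It is preferred to a simple alkyl ester because saponification would destroy the depside link. The forward step only has to spare the aryl ester, which hydrogenolysis does.

**12 to 11.** Ring B of 12 is taken back by formal addition of two hydrogens (at C1 and C6) to the cyclohexenone 11, the enol of a 3-acyloxy-2,4-dione. This retro-dehydrogenation adds no simplification in atom count, but it converts the two flanking phenols into a ketone and an enol, so no phenol has to be protected or distinguished. The forward reaction must remove the C6 and C1 hydrogens without oxidizing the benzylic positions, ring A or the product phenol.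

**11 to 5 and 10.** The O–C3 bond of ring B is cut, giving diazodione 5 and carboxylic acid 10. The neighbouring cut, the acyl C–O bond, would require a hydroxyl wedged between two oxygens to attack a carbonyl wedged between methoxy and propyl, and would require an air-sensitive 3-hydroxy-2,4-dione. Cutting at O–C3 lets the bond form at the unhindered carboxyl oxygen by carbenoid O–H insertion, and it splits the molecule into two halves of similar size. The forward step must favour O–H insertion over all other fates of a rhodium carbenoid.

**5 to 4.** The C3=N2 unit is removed, leading to dione ester 4. C3 is the only methylene between two ketones, so diazo transfer from a sulfonyl azide is expected to be regioselective. C1, between ketone and ester, carries one hydrogen and cannot become a diazo carbon.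

**4 to 1 and 2.** Ring B's carbocycle is opened at C2–C3 (Claisen bond) and C1–C6 (Michael bond), passing through adduct 3 to dibenzyl malonate 1 and (E)-hept-3-en-2-one 2. The alternative pairing of an acetoacetate with a hex-2-enoate forms the same ring but needs two different ester groups, which invites scrambling when the target ester is benzyl. With 1, both esters and the base are benzyl-derived. The forward reaction is the malonate–enone annulation long used for 5-alkylcyclohexane-1,3-diones.

**10 to 9, 7 and 6.** Acid 10 is traced to aldehyde 9 (oxidation level), then to 1,3-dimethoxy-5-propylbenzene 7 by cutting the ring–CHO bond, and to 5-propylresorcinol 6 by cutting both O–CH3 bonds. Electrophilic formylation is chosen over directed lithiation–carboxylation, because lithiation of 7 would occur between the two methoxy groups and give the wrong isomer.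

## Roads not taken

**Alternative 1:** Biomimetic folding of ring A on a ring B aryl ester. The cut is the C1–C2 bond of ring A. The phenol benzyl 2,4-bis(benzyloxy)-3-hydroxy-6-propylbenzoate A3 would be acylated to the aryl 3,5,7-trioxodecanoate A2. Aldol attack of chain C2 on the C7 ketone and dehydration would close ring A as the resorcylate A1, benzyl 2,4-bis(benzyloxy)-3-(2,4-dihydroxy-6-propylbenzoyloxy)-6-propylbenzoate. O-methylation of the two ring A phenols and hydrogenolysis of three benzyl groups would follow.

- Merits: the ester is made from an unhindered polyketide acyl donor, no diazo compound or carbenoid is involved, and ring B never changes oxidation level. In these respects it is cleaner than the chosen plan.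
- Weak points: the central problem is not solved but moved into A3, a ring B with three contiguous oxygens already differentiated, which needs its own multistep oxygenation and protection. A2 is an activated aryl ester of a β-keto acid. Lactonization through the C5 enol oxygen to a 4-hydroxy-2-pyranone, or Claisen closure from C6 onto C1, would each expel A3 and destroy the depside link. The 2-hydroxyl of ring A in A1 is hydrogen-bonded and slow to methylate.
- Comparison: the chosen plan spends one oxidation step (step 7) and a diazo intermediate, but it needs no differentiated trioxygenated arene and its ring closure (step 1) cannot cleave the ester, which does not yet exist.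

**Alternative 2:** Ring B folded from an acyloxy polyketide chain. The cut is the C1–C6 bond of ring B. In tert-butyl 4-(2,4-dimethoxy-6-propylbenzoyloxy)-7-methoxy-3,5-dioxodec-6-enoate A5, chain C2 would add to the enol ether carbon C7 with loss of the methoxy group. The ring would enolize directly to A4, tert-butyl 3-(2,4-dimethoxy-6-propylbenzoyloxy)-2,4-dihydroxy-6-propylbenzoate.

- Merits: ring B appears at the aromatic oxidation level with the ester already on C3, and A4 is one deprotection from the target. After its key step this road is one step shorter than the chosen one, and it needs no oxidant.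
- Weak points: in A5 the most acidic hydrogen is at C4, between two ketones and bearing the acyloxy group. Its enolate is unproductive and opens the way to acyl migration onto an enol oxygen. The C2 nucleophile needed for closure competes with attack of an enol oxygen on C7, which gives a 4-pyranone, the usual fate of such β-alkoxy enone tricarbonyl chains. Making A5 requires an acyloxy group on the central carbon of an acyclic 1,3-diketone, the same C–O bond problem as in the chosen plan but on a more fragile substrate. The tert-butyl ester must then be removed with strong acid from a decarboxylation-prone acid.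
- Comparison: the chosen plan pays one dehydrogenation. In return, the carbocycle is closed by a robust annulation before the oxygen is introduced, every intermediate is a stable cyclic dione, and the final deprotection is neutral.

**Alternative 3:** Ring A from a 2-pyrone by cycloaddition. The cut removes two C–C bonds of ring A. The aryl pyrone ester A7 (the A3 ester of 4-methoxy-2-oxo-6-propyl-2H-pyran-5-carboxylic acid) and 1,1-dimethoxyethene A8 would undergo Diels–Alder addition across pyrone C3 and C6. Decarboxylative cycloreversion and elimination of one methoxy group would give the arene A6, benzyl 2,4-bis(benzyloxy)-3-(2,4-dimethoxy-6-propylbenzoyloxy)-6-propylbenzoate. Hydrogenolysis would finish the synthesis.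

- Merits: the regiochemistry of ring A is fixed by the polarity of diene and dienophile, the cascade is thermal and neutral, and the endgame is the same hydrogenolysis as in the chosen plan. No oxidation-state adjustment is needed.
- Weak points: the key step builds ring A, which is available in three routine steps from 6, and it again relies on the differentiated phenol A3. A3 must be acylated at a hydroxyl flanked by two benzyloxy groups. A7 is an activated aryl ester heated with a nucleophilic ketene acetal and with the alcohol set free in the aromatization, both of which can cleave the depside link. A8 is moisture-sensitive and must be used in excess.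
- Comparison: this road is attractive if A3 were at hand, but for this target it invests its invention in the easy ring. The chosen plan places the key step on the bond that makes ring B difficult.

Key step: step 6

Assumption: compounds 4, 5 and 11 (and the related fallback compounds) are racemic and are drawn as the trans isomers and as single keto or enol tautomers; cis isomers and other tautomers converge on the same arene 12. Compounds 1, 2 and 6 and all reagents are taken as commercial.

## Route

Step 1
Reactants: 1 dibenzyl malonate; 2 (E)-hept-3-en-2-one
Product: 4 benzyl (±)-trans-2,4-dioxo-6-propylcyclohexane-1-carboxylate, via dibenzyl 2-(2-oxoheptan-4-yl)malonate 3 (not isolated)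
Conditions: NaOBn (1.0 M in BnOH), THF, 0 °C to 65 °C; then aq. HCl
Reagents that add atoms: none
Why: Michael addition of the malonate anion of 1 to the β-carbon of 2 gives 3, whose methyl ketone enolate closes the ring by intramolecular Claisen (Dieckmann-type) condensation on one benzyl ester, the classical malonate–enone route to 5-alkylcyclohexane-1,3-diones; benzyloxide as base cannot scramble the ester. C6 forms as a racemate and the enolizable C1 settles trans to the propyl group under the equilibrating conditions.

Step 2
Reactants: 4 benzyl (±)-trans-2,4-dioxo-6-propylcyclohexane-1-carboxylate
Product: 5 benzyl (±)-trans-3-diazo-2,4-dioxo-6-propylcyclohexane-1-carboxylate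
Conditions: p-ABSA, Et3N, MeCN, 0 °C to rt
Reagents that add atoms: 4-acetamidobenzenesulfonyl azide (p-ABSA), CC(=O)Nc1ccc(cc1)S(=O)(=O)N=[N+]=[N-]
Why: Regitz diazo transfer to the enolate of the cyclic 1,3-dione; C3 is the only doubly activated CH2, whereas C1 has a single hydrogen and cannot become a diazo carbon without C–C cleavage. The centres at C1 and C6 are not involved.

Step 3
Reactants: 6 5-propylbenzene-1,3-diol
Product: 7 1,3-dimethoxy-5-propylbenzene
Conditions: MeI, K2CO3, acetone, reflux
Reagents that add atoms: iodomethane, CI
Why: Williamson O-methylation of both phenols with a weak base in a polar aprotic solvent, where O-alkylation of resorcinols dominates over C-alkylation.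

Step 4
Reactants: 7 1,3-dimethoxy-5-propylbenzene
Product: 9 2,4-dimethoxy-6-propylbenzaldehyde, via N-(2,4-dimethoxy-6-propylbenzylidene)-N-methylmethanaminium chloride 8 (not isolated)
Conditions: POCl3, DMF, 0 °C then 70 °C; then ice–water
Reagents that add atoms: N,N-dimethylformamide, CN(C)C=O (formyl carbon); water, O (carbonyl oxygen)
Why: Vilsmeier–Haack formylation; the chloroiminium ion attacks the position para to one methoxy and ortho to the other (two equivalent sites by symmetry), which is less crowded than the site between the two methoxy groups, and hydrolysis of iminium salt 8 releases the aldehyde.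

Step 5
Reactants: 9 2,4-dimethoxy-6-propylbenzaldehyde
Product: 10 2,4-dimethoxy-6-propylbenzoic acid
Conditions: NaClO2, NaH2PO4, 2-methyl-2-butene, t-BuOH–H2O, rt
Reagents that add atoms: sodium chlorite, [Na+].[O-]Cl=O
Why: Pinnick oxidation of an aromatic aldehyde to the acid under buffered conditions; 2-methyl-2-butene removes hypochlorous acid so that the electron-rich ring is not chlorinated, and the methyl ethers are inert.

Step 6
Reactants: 5 benzyl (±)-trans-3-diazo-2,4-dioxo-6-propylcyclohexane-1-carboxylate; 10 2,4-dimethoxy-6-propylbenzoic acid
Product: 11 benzyl (±)-trans-3-(2,4-dimethoxy-6-propylbenzoyloxy)-4-hydroxy-2-oxo-6-propylcyclohex-3-ene-1-carboxylate (enol tautomer)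
Conditions: Rh2(OAc)4 (2 mol %), 10 (1.5 equiv), 4 Å MS, 1,2-dichloroethane, 80 °C, slow addition of 5
Reagents that add atoms: none
Why: Rh2(OAc)4 (dirhodium tetraacetate, divalent rhodium) is attacked at its axial site by the diazo carbon of 5 and expels N2 to give an electrophilic acceptor/acceptor carbenoid at C3. An oxygen of the carboxyl group of 10 adds to this carbon to form an oxonium ylide (or a closely related hydrogen-bonded transition state), and proton transfer releases the catalyst and the 3-acyloxy-2,4-dione, which settles as enol 11. The closest known reaction type is the dirhodium-tetracarboxylate-catalysed O–H insertion of carboxylic acids into 2-diazo-1,3-dicarbonyl compounds. No ring is closed and no stereocentre is created, because C3 ends up trigonal in the enol; the racemic trans centres at C1 and C6 are spectators that disappear in step 7. The step needs chemoselectivity for the acid O–H over the enolic O–H of a second molecule of 5 or of 11, over adventitious water, over electrophilic attack on the dimethoxyarene of 10 and over Wolff ring contraction. The substrate pair secures this: the carboxylic acid is the most acidic and least hindered O–H donor and is kept in excess while 5 is added slowly, the free arene positions of 10 are deactivated by the carboxyl group and flanked by substituents, and the metal-bound carbenoid formed at 80 °C does not follow the thermal or photochemical Wolff pathway. Because the new bond is made at oxygen, remote from the ortho substituents of 10, the crowding that would hamper acyl substitution plays no part, and because O2 and O4 of ring B are still carbonyl oxygens no phenol has to be protected or distinguished.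

Step 7
Reactants: 11 benzyl (±)-trans-3-(2,4-dimethoxy-6-propylbenzoyloxy)-4-hydroxy-2-oxo-6-propylcyclohex-3-ene-1-carboxylate
Product: 12 benzyl 3-(2,4-dimethoxy-6-propylbenzoyloxy)-2,4-dihydroxy-6-propylbenzoate
Conditions: DDQ (1.2 equiv), 1,4-dioxane, 80 °C
Reagents that add atoms: none
Why: Quinone dehydrogenation: DDQ abstracts hydride from the tertiary allylic C6–H of the β-keto ester enol, loss of a proton gives the dienone, and this tautomerizes irreversibly to the resorcinol, the known oxidative aromatization of cyclohexane-1,3-diones and cyclohexenones to phenols. The free hydroxyls of 12 are meta-related and the central oxygen is acylated, so no quinone can form, and the benzyl and aryl esters are inert to DDQ.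

Step 8
Reactants: 12 benzyl 3-(2,4-dimethoxy-6-propylbenzoyloxy)-2,4-dihydroxy-6-propylbenzoate
Product: 13 3-(2,4-dimethoxy-6-propylbenzoyloxy)-2,4-dihydroxy-6-propylbenzoic acid (CNP0211929.0)
Conditions: H2 (1 atm), 10% Pd/C, EtOAc, rt
Reagents that add atoms: none
Why: Hydrogenolysis of the benzyl ester over palladium on carbon under neutral conditions, the usual closing step of depside syntheses; the aryl ester, methyl ethers and phenols are untouched, and neither acid nor heat is applied to the decarboxylation-prone acid.

## Compound list

1 | dibenzyl malonate | O=C(CC(=O)OCc1ccccc1)OCc1ccccc1 | starting material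
2 | (E)-hept-3-en-2-one | CCC/C=C/C(C)=O | starting material
3 | dibenzyl 2-(2-oxoheptan-4-yl)malonate (racemic, one enantiomer drawn) | CCC[C@@H](C(C(=O)OCc1ccccc1)C(=O)OCc1ccccc1)CC(C)=O | intermediate
4 | benzyl (±)-trans-2,4-dioxo-6-propylcyclohexane-1-carboxylate (CO2Bn and propyl on opposite faces; largely enolized) | CCC[C@@H]1CC(=O)CC(=O)[C@H]1C(=O)OCc1ccccc1 | intermediate
5 | benzyl (±)-trans-3-diazo-2,4-dioxo-6-propylcyclohexane-1-carboxylate | CCC[C@@H]1CC(=O)C(=[N+]=[N-])C(=O)[C@H]1C(=O)OCc1ccccc1 | intermediate
6 | 5-propylbenzene-1,3-diol | CCCc1cc(O)cc(O)c1 | starting material
7 | 1,3-dimethoxy-5-propylbenzene | CCCc1cc(OC)cc(OC)c1 | intermediate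
8 | N-(2,4-dimethoxy-6-propylbenzylidene)-N-methylmethanaminium chloride | CCCc1cc(OC)cc(OC)c1C=[N+](C)C.[Cl-] | intermediate
9 | 2,4-dimethoxy-6-propylbenzaldehyde | CCCc1cc(OC)cc(OC)c1C=O | intermediate
10 | 2,4-dimethoxy-6-propylbenzoic acid | CCCc1cc(OC)cc(OC)c1C(=O)O | intermediate
11 | benzyl (±)-trans-3-(2,4-dimethoxy-6-propylbenzoyloxy)-4-hydroxy-2-oxo-6-propylcyclohex-3-ene-1-carboxylate (enol tautomer) | CCCc1cc(OC)cc(OC)c1C(=O)OC1=C(O)C[C@@H](CCC)[C@H](C(=O)OCc2ccccc2)C1=O | intermediate
12 | benzyl 3-(2,4-dimethoxy-6-propylbenzoyloxy)-2,4-dihydroxy-6-propylbenzoate | CCCc1cc(OC)cc(OC)c1C(=O)Oc1c(O)cc(CCC)c(C(=O)OCc2ccccc2)c1O | intermediate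
13 | 3-(2,4-dimethoxy-6-propylbenzoyloxy)-2,4-dihydroxy-6-propylbenzoic acid | CCCc1cc(OC)cc(OC)c1C(=O)Oc1c(O)cc(CCC)c(C(=O)O)c1O | target

## Step count and least certain steps

Total step count: 8. Longest linear sequence: 6 steps (steps 3, 4, 5, 6, 7 and 8, from 6). The ring B branch (steps 1 and 2) joins at step 6.

**Step 6 (key step).** The most likely failure is diversion of the carbenoid. Possible diversions are insertion into water or into the enolic O–H of a second molecule of 5 or of 11, electrophilic attack on the arene of 10, and ring contraction at the temperature needed to decompose the stabilized diazodione. The free acid may also slow the catalyst by coordination. The fallback replaces the diazo group with a trivalent-iodine leaving group. It sets out from 4, which with PhI(OAc)2 and Na2CO3 in MeOH–CH2Cl2 should give the phenyliodonium ylide benzyl (±)-trans-2,4-dioxo-3-(phenyliodonio)-6-propylcyclohexan-3-ide-1-carboxylate F1. Warming F1 with acid 10 should protonate C3 and then couple carboxylate and carbon at iodine with release of iodobenzene, if need be with Cu(acac)2 as catalyst. This forms the same O–C3 bond without a free or metal carbenoid, by-passes 5, and returns to the route at 11.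

**Step 7.** Hydride abstraction may be slow from a substrate held as a strongly hydrogen-bonded enol. In that case covalent coupling of the enol with the quinone, acyl migration to a neighbouring oxygen on prolonged heating, or oxidation of the product phenol could compete. The fallback replaces hydride abstraction by a syn-elimination. It sets out from 11, which with PhSeCl and pyridine in CH2Cl2 at 0 °C should be selenenylated at C1, on the face away from the propyl group. This gives benzyl (±)-3-(2,4-dimethoxy-6-propylbenzoyloxy)-4-hydroxy-2-oxo-1-(phenylselanyl)-6-propylcyclohex-3-ene-1-carboxylate F2. Oxidation with H2O2 at 0 °C should give the selenoxide, benzyl (±)-3-(2,4-dimethoxy-6-propylbenzoyloxy)-4-hydroxy-2-oxo-1-(phenylseleninyl)-6-propylcyclohex-3-ene-1-carboxylate F3. Its selenium is cis to the C6 hydrogen, so syn-elimination should follow below room temperature, and the resulting dienone tautomerizes to the arene. The path returns to the route at 12.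

**Step 1.** Claisen closure may be incomplete, leaving 3. The benzyl ester may also be lost by hydrolysis and decarboxylation during the acidic work-up, and benzyl alcohol must be separated from an enolic product. The fallback runs the annulation in its classical form and changes the ester afterwards. It sets out from 2, which with commercial dimethyl malonate and NaOMe in MeOH should give, through dimethyl 2-(2-oxoheptan-4-yl)malonate F4, methyl (±)-trans-2,4-dioxo-6-propylcyclohexane-1-carboxylate F5. Heating F5 with benzyl alcohol in toluene, with removal of the alcohol set free, should transesterify the β-keto ester through its acylketene and return to the route at 4.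

**Step 4.** The electrophilic substitution may be sluggish or misdirected, since the chloroiminium ion is a weak and bulky electrophile and the reacting position is flanked by propyl and methoxy. Attack between the two methoxy groups or a second formylation would cost material. The fallback changes the way the carboxyl carbon is introduced. It sets out from 7, which with NBS in MeCN should brominate para to a methoxy group to give 2-bromo-1,5-dimethoxy-3-propylbenzene F6. Bromine–lithium exchange with n-BuLi in THF at −78 °C should give (2,4-dimethoxy-6-propylphenyl)lithium F7, and carboxylation with CO2 followed by acidic work-up returns to the route at 10, by-passing 9 and step 5.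

## Further compounds

F1 | step 6 | benzyl (±)-trans-2,4-dioxo-3-(phenyliodonio)-6-propylcyclohexan-3-ide-1-carboxylate (phenyliodonium ylide of 4) | CCC[C@@H]1CC(=O)[C-]([I+]c2ccccc2)C(=O)[C@H]1C(=O)OCc1ccccc1
F2 | step 7 | benzyl (±)-3-(2,4-dimethoxy-6-propylbenzoyloxy)-4-hydroxy-2-oxo-1-(phenylselanyl)-6-propylcyclohex-3-ene-1-carboxylate (PhSe trans to propyl) | CCCc1cc(OC)cc(OC)c1C(=O)OC1=C(O)C[C@@H](CCC)[C@](C(=O)OCc2ccccc2)([Se]c2ccccc2)C1=O
F3 | step 7 | benzyl (±)-3-(2,4-dimethoxy-6-propylbenzoyloxy)-4-hydroxy-2-oxo-1-(phenylseleninyl)-6-propylcyclohex-3-ene-1-carboxylate (selenoxide, mixture at selenium) | CCCc1cc(OC)cc(OC)c1C(=O)OC1=C(O)C[C@@H](CCC)[C@](C(=O)OCc2ccccc2)([Se](=O)c2ccccc2)C1=O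
F4 | step 1 | dimethyl 2-(2-oxoheptan-4-yl)malonate (racemic, one enantiomer drawn) | CCC[C@@H](C(C(=O)OC)C(=O)OC)CC(C)=O
F5 | step 1 | methyl (±)-trans-2,4-dioxo-6-propylcyclohexane-1-carboxylate | CCC[C@@H]1CC(=O)CC(=O)[C@H]1C(=O)OC
F6 | step 4 | 2-bromo-1,5-dimethoxy-3-propylbenzene | CCCc1cc(OC)cc(OC)c1Br
F7 | step 4 | (2,4-dimethoxy-6-propylphenyl)lithium | CCCc1cc(OC)cc(OC)c1[Li]
A1 | alternative 1 | benzyl 2,4-bis(benzyloxy)-3-(2,4-dihydroxy-6-propylbenzoyloxy)-6-propylbenzoate | CCCc1cc(O)cc(O)c1C(=O)Oc1c(OCc2ccccc2)cc(CCC)c(C(=O)OCc2ccccc2)c1OCc1ccccc1
A2 | alternative 1 | 2,6-bis(benzyloxy)-3-(benzyloxycarbonyl)-4-propylphenyl 3,5,7-trioxodecanoate | CCCC(=O)CC(=O)CC(=O)CC(=O)Oc1c(OCc2ccccc2)cc(CCC)c(C(=O)OCc2ccccc2)c1OCc1ccccc1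
A3 | alternative 1 | benzyl 2,4-bis(benzyloxy)-3-hydroxy-6-propylbenzoate | CCCc1cc(OCc2ccccc2)c(O)c(OCc2ccccc2)c1C(=O)OCc1ccccc1
A4 | alternative 2 | tert-butyl 3-(2,4-dimethoxy-6-propylbenzoyloxy)-2,4-dihydroxy-6-propylbenzoate | CCCc1cc(OC)cc(OC)c1C(=O)Oc1c(O)cc(CCC)c(C(=O)OC(C)(C)C)c1O
A5 | alternative 2 | tert-butyl 4-(2,4-dimethoxy-6-propylbenzoyloxy)-7-methoxy-3,5-dioxodec-6-enoate (racemic, enol ether geometry not defined) | CCCC(OC)=CC(=O)C(OC(=O)c1c(CCC)cc(OC)cc1OC)C(=O)CC(=O)OC(C)(C)C
A6 | alternative 3 | benzyl 2,4-bis(benzyloxy)-3-(2,4-dimethoxy-6-propylbenzoyloxy)-6-propylbenzoate | CCCc1cc(OC)cc(OC)c1C(=O)Oc1c(OCc2ccccc2)cc(CCC)c(C(=O)OCc2ccccc2)c1OCc1ccccc1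
A7 | alternative 3 | 2,6-bis(benzyloxy)-3-(benzyloxycarbonyl)-4-propylphenyl 4-methoxy-2-oxo-6-propyl-2H-pyran-5-carboxylate | CCCc1oc(=O)cc(OC)c1C(=O)Oc1c(OCc2ccccc2)cc(CCC)c(C(=O)OCc2ccccc2)c1OCc1ccccc1
A8 | alternative 3 | 1,1-dimethoxyethene | C=C(OC)OC
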